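The route rests on cutting the C4a–C5 bond of ring A, which unravels the 5,8-hydroquinone into a four-carbon squarate fragment hung on a finished pyranone (ring C) that already carries the trimethoxyphenyl ring B. The feature exploited is ring A itself: para-related C5–OH and C8–OH, C7–OMe and C6–H, fused to ring C at C4a–C8a. Heating a 4-hydroxy-3-methoxycyclobutenone bonded through its carbinol carbon to pyranone C6 opens the four-membered ring to a dienylketene and closes ring A onto pyranone C5 in one operation, delivering both phenols and the C6/C7 pattern with no protecting groups. The pyranone comes from pyromeconic acid by bromination, methylation and Suzuki coupling.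

Key step: step 6

Remark: the target has no stereocentre and no configurationally stable axis, so "single enantiomer" calls for no control; the carbinol centre of 10 is racemic and is erased in step 6. A furylcarbinol (Achmatowicz) entry to the pyranone was not used, because its rearrangement product is two hydrogens short of the 3-hydroxy-4-pyranone oxidation level and would need extra oxidation steps.

Step 1
Reactants: 1 3-hydroxy-4H-pyran-4-one (pyromeconic acid)
Product: 2 2-bromo-3-hydroxy-4H-pyran-4-one
Conditions: NBS (1.0 equiv), MeCN, 0 °C to rt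
Reagents that add atoms: N-bromosuccinimide, O=C1CCC(=O)N1Br
Why: Electrophilic bromination of the enolic hydroxypyranone should go to C2, the carbon ortho to the hydroxyl (the enol β-carbon), as in the halogenation of kojic acid and allomaltol next to their hydroxyl.

Step 2
Reactants: 2 2-bromo-3-hydroxy-4H-pyran-4-one
Product: 3 2-bromo-3-methoxy-4H-pyran-4-one
Conditions: MeI, K2CO3, DMF, rt
Reagents that add atoms: iodomethane, CI
Why: Williamson O-methylation of the acidic enolic hydroxyl, with carbonate too weak a nucleophile to displace the vinylogous acyl bromide.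

Step 3
Reactants: 3 2-bromo-3-methoxy-4H-pyran-4-one; 4 (2,3,4-trimethoxyphenyl)boronic acid
Product: 5 3-methoxy-2-(2,3,4-trimethoxyphenyl)-4H-pyran-4-one
Conditions: Pd(OAc)2 (cat.), SPhos (cat.), K3PO4, toluene/H2O 10:1, 80 °C
Reagents that add atoms: none
Why: Suzuki–Miyaura coupling, in which the C2–Br bond of a β-alkoxy enone undergoes oxidative addition readily and the biaryl phosphine copes with the two ortho methoxy groups at the new bond.

Step 4
Reactants: 6 dimethyl squarate
Product: 8 3-methoxycyclobut-3-ene-1,2-dione (methyl semisquarate), via 4-hydroxy-2,3-dimethoxycyclobutenone 7 (not isolated)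
Conditions: LiAlH(OtBu)3, THF, −78 to 0 °C; then 6 M HCl, CH2Cl2, rt
Reagents that add atoms: none
Why: A hindered hydride should reduce one squarate carbonyl in a 1,2-sense, and acid then ionises the allylic alcohol and hydrolyses the methoxy-stabilised cation with loss of methanol, the standard squarate-to-cyclobutenedione transposition.

Step 5
Reactants: 5 3-methoxy-2-(2,3,4-trimethoxyphenyl)-4H-pyran-4-one; 8 3-methoxycyclobut-3-ene-1,2-dione
Product: 10 6-(1-hydroxy-2-methoxy-4-oxocyclobut-2-en-1-yl)-3-methoxy-2-(2,3,4-trimethoxyphenyl)-4H-pyran-4-one (racemic), via 6-lithiopyranone 9 (not isolated)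
Conditions: LiTMP (from TMPH, n-BuLi), THF, −78 °C; cannulate into 8 (1.3 equiv), THF, −78 °C; aq. NH4Cl at −78 °C
Reagents that add atoms: none
Why: Deprotonative lithiation should take C6–H, the ring C–H next to the ring oxygen at the β-position of the vinylogous ester (the regiochemistry of C6 lithiation of uracils and C2 lithiation of isoflavones and 4-quinolones), and the vinyllithium then adds 1,2 to the C2 carbonyl of 8, the ketone not deactivated as a vinylogous ester, so the carbinol carbon ends up next to C–OMe; the new stereocentre forms racemic and is irrelevant.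

Step 6
Reactants: 10 6-(1-hydroxy-2-methoxy-4-oxocyclobut-2-en-1-yl)-3-methoxy-2-(2,3,4-trimethoxyphenyl)-4H-pyran-4-one
Product: 13 5,8-dihydroxy-3,7,2',3',4'-pentamethoxyflavone, via dienylketene 11 (not isolated), via 4aH-cyclohexadienone 12 (not isolated)
Conditions: degassed toluene (0.01 M), 110 °C, Ar (p-xylene, 138 °C if slow); aq. Na2S2O4 wash on work-up
Reagents that add atoms: none
Why: Thermal conrotatory 4π opening of the cyclobutenone C1–C4 bond should give dienylketene 11, whose ketene carbon bonds to pyranone C5 to give dienone 12, which enolises to the aromatic hydroquinone. The closest known reaction type is the Moore rearrangement of 4-aryl- and 4-alkenyl-4-hydroxycyclobutenones to hydroquinones. Ring A closes as a six-membered carbocycle by a thermally allowed disrotatory 6π electrocyclisation across the ketene C=C, the C(OMe)=C(OH) bond and the pyranone C5=C6 bond. No stereocentre is created, and the racemic carbinol carbon becomes the sp2 carbon C8. The step needs the hydroxyl to rotate outward so that the pyranonyl group lies beside the ketene, which the donor character of the OH secures, and closure at C5 is the only option because it is the sole carbon ortho to the attachment point and the nucleophilic α-carbon of the vinylogous ester. The oxygenation pattern is preset by the cyclobutenone: ketene carbon to C5–OH, CH to C6, C–OMe to C7, carbinol carbon to C8–OH.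

Compound list
1 | 3-hydroxy-4H-pyran-4-one (pyromeconic acid) | O=c1ccocc1O | starting material
2 | 2-bromo-3-hydroxy-4H-pyran-4-one | O=c1ccoc(Br)c1O | intermediate
3 | 2-bromo-3-methoxy-4H-pyran-4-one | COc1c(Br)occc1=O | intermediate
4 | (2,3,4-trimethoxyphenyl)boronic acid | COc1ccc(B(O)O)c(OC)c1OC | starting material
5 | 3-methoxy-2-(2,3,4-trimethoxyphenyl)-4H-pyran-4-one | COc1ccc(-c2occc(=O)c2OC)c(OC)c1OC | intermediate
6 | dimethyl squarate (3,4-dimethoxycyclobut-3-ene-1,2-dione) | COC1=C(OC)C(=O)C1=O | starting material
7 | 4-hydroxy-2,3-dimethoxycyclobut-2-en-1-one (racemic, not isolated) | COC1=C(OC)C(=O)C1O | intermediate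
8 | 3-methoxycyclobut-3-ene-1,2-dione (methyl semisquarate) | COC1=CC(=O)C1=O | intermediate
9 | 6-lithio-3-methoxy-2-(2,3,4-trimethoxyphenyl)-4H-pyran-4-one (not isolated) | COc1ccc(-c2oc([Li])cc(=O)c2OC)c(OC)c1OC | intermediate
10 | 6-(1-hydroxy-2-methoxy-4-oxocyclobut-2-en-1-yl)-3-methoxy-2-(2,3,4-trimethoxyphenyl)-4H-pyran-4-one (racemic carbinol) | COC1=CC(=O)C1(O)C1=CC(=O)C(OC)=C(c2ccc(OC)c(OC)c2OC)O1 | intermediate
11 | 6-[(1Z)-1-hydroxy-2-methoxy-4-oxobuta-1,3-dien-1-yl]-3-methoxy-2-(2,3,4-trimethoxyphenyl)-4H-pyran-4-one (dienylketene, not isolated) | O=C=C/C(OC)=C(O)\C1=CC(=O)C(OC)=C(c2ccc(OC)c(OC)c2OC)O1 | intermediate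
12 | 8-hydroxy-3,7-dimethoxy-2-(2,3,4-trimethoxyphenyl)-4aH-chromene-4,5-dione (racemic, not isolated) | O=C1C=C(OC)C(O)=C2OC(c3ccc(OC)c(OC)c3OC)=C(OC)C(=O)C12 | intermediate
13 | 5,8-dihydroxy-3,7,2',3',4'-pentamethoxyflavone (achiral) | COc1ccc(-c2oc3c(O)c(OC)cc(O)c3c(=O)c2OC)c(OC)c1OC | target

Total step count: 6
Longest linear sequence: 5 (steps 1, 2, 3, 5, 6); step 4 is a one-step side branch.

Steps most likely to fail

Step 6. The dienylketene may be drained before ring closure, either by inward rotation of the hydroxyl and lactonisation to a butenolide or by acylating the product phenols, and the electron-rich hydroquinone may be lost to oxidation while hot. The fallback sets out from 10 and masks the carbinol first. Silylation with TMSOTf and 2,6-lutidine in CH2Cl2 at −78 °C should give the trimethylsilyl ether of the precursor F1. The same thermolysis in degassed toluene should then deliver the oxidation-resistant 8-O-trimethylsilyl hydroquinone F2, since a silyloxy group cannot trap the ketene. Dilute aqueous HCl in THF removes the silyl group and the route comes back at 13.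

Step 5. Deprotonation may not be clean at C6 (competition from C5 or the aryl ring), or the lithiated pyranone may ring-open or add in conjugate fashion before productive trapping. The fallback sets out from 5 and fixes the metalation site in an isolable intermediate. Zincation with TMPZnCl·LiCl in THF at rt, which is directed to the position next to the ring oxygen in chromones and 4-pyranones, should give the pyranon-6-ylzinc chloride F3. Iodine then gives the 6-iodopyranone F4. Iodine–magnesium exchange with iPrMgCl·LiCl in THF at −78 °C should give the pyranon-6-ylmagnesium chloride F5. Adding this to 8 at −78 °C returns the route at 10.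

Step 3. Protodeboronation of the electron-rich ortho-methoxy boronic acid and hydrolytic displacement of the vinylogous acyl bromide by aqueous base may outrun the coupling. The fallback sets out from 3 and swaps to a base-free, water-free organozinc partner. (2,3,4-Trimethoxyphenyl)zinc chloride F6 is made from commercial 1-bromo-2,3,4-trimethoxybenzene with Mg turnings, LiCl and ZnCl2 in THF. Negishi coupling with 3 under Pd(PPh3)4 in THF at 50 °C returns the route at 5.

Further compounds
F1 | step 6 | 3-methoxy-6-[2-methoxy-4-oxo-1-(trimethylsilyloxy)cyclobut-2-en-1-yl]-2-(2,3,4-trimethoxyphenyl)-4H-pyran-4-one (racemic) | COC1=CC(=O)C1(O[Si](C)(C)C)C1=CC(=O)C(OC)=C(c2ccc(OC)c(OC)c2OC)O1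
F2 | step 6 | 5-hydroxy-3,7-dimethoxy-2-(2,3,4-trimethoxyphenyl)-8-(trimethylsilyloxy)-4H-chromen-4-one | COc1ccc(-c2oc3c(O[Si](C)(C)C)c(OC)cc(O)c3c(=O)c2OC)c(OC)c1OC
F3 | step 5 | [5-methoxy-4-oxo-6-(2,3,4-trimethoxyphenyl)-4H-pyran-2-yl]zinc chloride | COc1ccc(-c2oc([Zn]Cl)cc(=O)c2OC)c(OC)c1OC
F4 | step 5 | 6-iodo-3-methoxy-2-(2,3,4-trimethoxyphenyl)-4H-pyran-4-one | COc1ccc(-c2oc(I)cc(=O)c2OC)c(OC)c1OC
F5 | step 5 | [5-methoxy-4-oxo-6-(2,3,4-trimethoxyphenyl)-4H-pyran-2-yl]magnesium chloride | COc1ccc(-c2oc([Mg]Cl)cc(=O)c2OC)c(OC)c1OC
F6 | step 3 | (2,3,4-trimethoxyphenyl)zinc chloride | COc1ccc([Zn]Cl)c(OC)c1OC
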